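(The readings were computed from invented constants; noise was put on by code.)

At 25 min, the time of reading, the gamma flask stands at 31.7 % monomer in chains, so that reading answers "now". The other questions depend on what the chains do during a further wait.

all flasks: free monomer 0.020 M
- gamma: initiator 1 mM; temperature −20 °C; the very flask that is asked about, followed so far
- alpha: initiator 1 mM; temperature −25 °C; run made earlier
- flask: initiator 1.0 mM; temperature −20 °C; time 25 min

- gamma (time / min: monomer in chains / %): 1.33: 80.9; 4.00: 77.1; 8.00: 66.6; 10.0: 61.6; 15.0: 49.9; 20.0: 40.3; 25.0: 31.7
- alpha (time / min: monomer in chains / %): 1.33: 81.7; 4.00: 84.4; 8.00: 79.3; 10.0: 76.9; 15.0: 70.3; 20.0: 63.0; 25.0: 57.9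

(readings scatter by 0.3 percentage points)

- north-west: at 25 min add free monomer, 50.0 % of the amount charged, then wait 25 min
- south-west: change nothing and wait 25 min more
- west: at 25 min take out 90 % of the monomer in chains then present, then wait 25 min
- south-east: at 25 min raise the temperature by 15 K, then wait 25 min

- what is taken out of monomer in chains is counted as made
- additions bring no volume worth counting

1. monomer in chains, in percent of the free monomer first charged, at 25 min
2. what to do for the largest gain in monomer in chains; "none" if nothing gains more than 2 percentage points (north-west / south-west / west / south-east / none)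
3. monomer in chains present, with what was taken out counted in, in percent of the free monomer first charged, after south-west
4. monomer in chains present, with what was taken out counted in, in percent of the free monomer first charged, after south-east

Two numbers in the gamma run seem at odds. Monomer in chains falls 12 percentage points from 10.0 min to 15.0 min, but 8.6 points from 20.0 min to 25.0 min, so the loss slows. Yet each stretch keeps nearly the same share: 0.810, then 0.787. That looks like first-order decay. Read the rate constant from the last stretch:

k = ln(y₆/y₇)/Δt = 0.0480 min⁻¹

f = exp(−k·wait) = 0.301

f is the survival factor, the share of monomer in chains that outlasts the wait. Your reckoning for gamma, an estimate that counts all added monomer as chains at once: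

south-west: [monomer in chains]·f = 9.55 %

west: 29.5 %

north-west: 24.6 %

Each falls below the present reading. The alpha run gives 0.0169 min⁻¹ over the same stretch. That colder run reads below k, so you expect the rise of 15 K to lower f and south-east to end under south-west. Your choice is none.

The forecast gave 31.8 %, north-west, 3 % and 0.5 %, saying of adding monomer: “This is probably best, though close to west.” On best and g2 it differs from your reckoning.

The flask gives 31.9 %, none, 9.60 % and 0 %. West loses least, at −2.1 points.

    initiator → 2 initiating radical (k = 0.00150 s⁻¹, Ea = 70.0 kJ mol⁻¹)
    free monomer + initiating radical → growing radical + monomer in chains (k = 3.60 × 10⁶ M⁻¹ s⁻¹, Ea = 12.0 kJ mol⁻¹)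
    free monomer + growing radical → monomer in chains + growing radical, rate k3*[growing radical]*[free monomer] (k = 1.10 × 10⁵ M⁻¹ s⁻¹, Ea = 8.00 kJ mol⁻¹)
    2 growing radical → dead chain (k = 1.00 × 10⁷ M⁻¹ s⁻¹, Ea = 14.0 kJ mol⁻¹)
    free monomer ⇌ dormant form (K = 2.70, k = 0.00710 s⁻¹, Ea = 69.0 kJ mol⁻¹, ΔH = 3.00 kJ mol⁻¹)
    monomer in chains → over-reaction product (k = 8.10 × 10⁻⁴ s⁻¹, Ea = 78.0 kJ mol⁻¹)
    (constants at −20 °C)

At 25.0 min in the gamma flask, monomer in chains is made at 0.0370 of the rate at which it is used up. Its half-life by the step to over-reaction product is then 14 min, which makes the survival factor 0.297. Read at 1.0 h, the same flask is reckoned with k at 5.91 %, and it holds 5.91 %.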